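**Retrosynthetic overview**

1. Target 37 ← cleavage of one tert-butyl ester and four TBS ethers ← C8 ester 35 (Yamaguchi coupling with acid 34) ← alcohol 29 ← cyclohexanone 28.
2. Key disconnection C9–C10: 28 ← open-chain tert-butyl β-keto ester 24 with a free E allylic C2–OH. Heating gives an acylketene, then a temporary ten-membered β-keto lactone, then a transannular Carroll [3,3] shift; the O–C2/ester tether is absent from the target and leaves as CO2.
3. Enabling feature: C8 (oxygenated), the C9 methylene and C10 with its vinyl group C1=C2 form a γ,δ-unsaturated carbonyl array. The ring C5–C10 can form as a chair trans-fused to the pericyclic chair (an oxa-germacradiene-to-elemane shift), so the equatorial C5 side chain fixes C10.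
4. 24 ← C6/C7 by a magnesium-halide-catalysed anti-aldol (succinate imide 8 + enal 5); C5 by Claisen chirality transfer from the C1 carbinol of a glycerate-derived diol, whose C2–OH later becomes the tether; methylene carbons C13 and C3 by α-methylenation.
5. Ring order: ten-membered lactone 26 (temporary) → cyclohexane (the only ring of the target).

Key step: step 17

Remark (numbering): locants C1–C15 follow elemane numbering: ring C5–C6–C7–C8–C9–C10; vinyl C1=C2 and methyl C14 on C10; C4(=C3)–C15 on C5; C11(=C13)–C12 on C7; primed locants are the C8 acyl group; TBS = tert-butyldimethylsilyl, PMB = 4-methoxybenzyl.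

Remark (chemistry): α-isocupreine (quinine-derived pseudo-enantiomer of β-isocupreidine) is assumed to be made from quinine beforehand; the hydroxy acid target is handled cold and near neutral pH because the C6 hydroxyl can lactonise onto C12.

**Route**

Step 1
Reactants: 1 methyl (4R)-2,2-dimethyl-1,3-dioxolane-4-carboxylate
Product: 3 1-[(4R)-2,2-dimethyl-1,3-dioxolan-4-yl]ethan-1-one, via Weinreb amide 2 (not isolated)
Conditions: MeNH(OMe)·HCl, i-PrMgCl, THF, −20 °C; then MeMgBr, −20 → 0 °C
Reagents that add atoms: methylmagnesium bromide, C[Mg]Br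
Why: One-pot Weinreb ketone synthesis, in which the chelated tetrahedral adduct of amide 2 with MeMgBr stops at the ketone and the low temperature preserves the α-alkoxy stereocentre.

Step 2
Reactants: 3 1-[(4R)-2,2-dimethyl-1,3-dioxolan-4-yl]ethan-1-one
Product: 4 (2E)-3-[(4S)-2,2-dimethyl-1,3-dioxolan-4-yl]-N-methoxy-N-methylbut-2-enamide
Conditions: (EtO)2P(O)CH2C(O)N(OMe)Me, NaH, THF, 0 → 50 °C
Reagents that add atoms: diethyl {2-[methoxy(methyl)amino]-2-oxoethyl}phosphonate, CCOP(=O)(CC(=O)N(C)OC)OCC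
Why: Horner–Wadsworth–Emmons olefination of the methyl ketone should favour the E alkene (amide trans to the branched dioxolanyl group), the minor Z isomer being removed by chromatography.

Step 3
Reactants: 4 (2E)-unsaturated Weinreb amide
Product: 5 (2E)-3-[(4S)-2,2-dimethyl-1,3-dioxolan-4-yl]but-2-enal
Conditions: i-Bu2AlH, THF, −78 °C; aq. KNaC4H4O6
Reagents that add atoms: none
Why: Hydride reduction of a Weinreb amide stops at the aldehyde because the chelated aluminium hemiaminal collapses only on work-up.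

Step 4
Reactants: 6 4-tert-butoxy-4-oxobutanoic acid; 7 (4R)-4-benzyl-1,3-oxazolidin-2-one
Product: 8 tert-butyl 4-[(4R)-4-benzyl-2-oxo-1,3-oxazolidin-3-yl]-4-oxobutanoate
Conditions: t-BuCOCl, Et3N, THF, −20 °C; then 7, LiCl, −20 °C → rt
Reagents that add atoms: none
Why: N-Acylation of the oxazolidinone through the mixed pivalic anhydride gives the succinate imide.

Step 5
Reactants: 8 succinate imide; 5 enal
Product: 10 anti-aldol adduct (6S,7S) with free C6 hydroxyl, via trimethylsilyl ether 9 (not isolated)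
Conditions: MgCl2 (20 mol %), Et3N, Me3SiCl, EtOAc, 23 °C; then citric acid, MeOH, 0 °C
Reagents that add atoms: none
Why: Magnesium-halide-catalysed direct anti-aldol of an N-acyl oxazolidinone, in which the MgCl2-chelated Z enolate of the (R)-benzyl imide should add to the non-epimerisable enal through a boat transition state on the face away from the benzyl group, setting C7 (S) and C6 (S, anti), while O-silylation turns the catalyst over.

Step 6
Reactants: 10 anti-aldol adduct
Product: 11 C6 TBS ether of 10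
Conditions: TBSOTf, 2,6-lutidine, CH2Cl2, −78 → 0 °C
Reagents that add atoms: tert-butyldimethylsilyl trifluoromethanesulfonate, CC(C)(C)[Si](C)(C)OS(=O)(=O)C(F)(F)F
Why: Silylation of the secondary allylic alcohol under buffered conditions that leave the acetonide intact.

Step 7
Reactants: 11 C6 TBS ether
Product: 14 tert-butyl acrylate (C11=C13 methylene installed), via Mannich base 12 (not isolated), via methiodide 13 (not isolated)
Conditions: LiN(i-Pr)2, THF, −78 °C; CH2=NMe2+ I−, −78 → 0 °C; then MeI, CH2Cl2, rt; then aq. NaHCO3, rt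
Reagents that add atoms: N,N-dimethylmethyleneiminium iodide, C=[N+](C)C.[I-]
Why: Mannich-type α-methylenation of an ester, in which the amide base deprotonates the unhindered CH2 of the tert-butyl ester (the imide α-hydrogen is shielded by allylic 1,3-strain) and quaternisation followed by mild-base loss of trimethylamine gives the acrylate without touching C7.

Step 8
Reactants: 14 acrylate acetonide
Product: 15 C1,C2-diol
Conditions: AcOH/THF/H2O (3:1:1), 40 °C
Reagents that add atoms: none
Why: Acid hydrolysis of the terminal acetonide, which the secondary TBS ether, the imide and the tert-butyl ester tolerate.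

Step 9
Reactants: 15 C1,C2-diol
Product: 16 C2 PMB ether with free C1 hydroxyl
Conditions: Bu2SnO, MeOH, 65 °C; then 4-MeOC6H4CH2Cl, Bu4NI (cat.), toluene, 70 °C
Reagents that add atoms: 4-methoxybenzyl chloride, COc1ccc(CCl)cc1
Why: Regioselective stannylene-acetal alkylation, in which the dibutylstannylene acetal of the 1,2-diol reacts at the primary oxygen.

Step 10
Reactants: 16 C2 PMB ether
Product: 18 C15 aldehyde with C5 stereocentre and E C10=C1 alkene, via allyl vinyl ether 17 (not isolated)
Conditions: n-BuOCH=CH2, Pd(OCOCF3)2 (5 mol %), 4,7-diphenyl-1,10-phenanthroline (5 mol %), Et3N, 75 °C; then xylene, 140 °C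
Reagents that add atoms: butyl vinyl ether, C=COCCCC
Why: Palladium-catalysed transfer vinylation followed by an aliphatic Claisen rearrangement, whose chair transition state with the CH2OPMB group equatorial should relay the C1 configuration to C5 (R by CIP here), give the E alkene and form the new bond anti to the C7 branch on C6 (matched case).

Step 11
Reactants: 18 C15 aldehyde
Product: 19 α-methylene aldehyde (C4=C3 installed)
Conditions: aq. CH2O, pyrrolidine (10 mol %), EtCO2H (10 mol %), i-PrOH, 45 °C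
Reagents that add atoms: formaldehyde, C=O
Why: Amine-catalysed α-methylenation of an aldehyde (enamine Mannich condensation then elimination) under near-neutral conditions that leave the imide and C7 untouched.

Step 12
Reactants: 19 α-methylene aldehyde
Product: 20 C15 allylic alcohol
Conditions: NaBH4, CeCl3·7H2O, MeOH, −40 °C
Reagents that add atoms: none
Why: Luche 1,2-reduction of the enal, too cold and brief to reduce the imide or the acrylate ester.

Step 13
Reactants: 20 C15 allylic alcohol
Product: 21 C15 TBS ether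
Conditions: TBSCl, imidazole, DMF, 0 °C
Reagents that add atoms: tert-butyldimethylsilyl chloride, CC(C)(C)[Si](C)(C)Cl
Why: Standard silylation of the primary allylic alcohol.

Step 14
Reactants: 21 C15 TBS ether
Product: 22 C8 carboxylic acid
Conditions: LiOH, H2O2, THF/H2O, 0 °C; then Na2SO3; 1 M HCl to pH 4
Reagents that add atoms: lithium hydroperoxide (from LiOH and H2O2), [Li+].[O-]O
Why: Hydroperoxide cleavage of the N-acyl oxazolidinone at the exocyclic carbonyl releases the acid and the auxiliary while the hindered tert-butyl acrylate and the silyl ethers should survive at 0 °C.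

Step 15
Reactants: 22 C8 carboxylic acid
Product: 23 tert-butyl β-keto ester (C9 and the ester carbon added)
Conditions: 1,1'-carbonyldiimidazole, THF, rt; then Mg(O2CCH2CO2t-Bu)2 [from t-BuO2CCH2CO2H and Mg(OEt)2], THF, rt; aq. NH4Cl
Reagents that add atoms: 3-tert-butoxy-3-oxopropanoic acid (as its magnesium salt), CC(C)(C)OC(=O)CC(=O)O
Why: Masamune-type β-keto ester synthesis, in which the acyl imidazolide C-acylates the magnesium malonate and loses CO2 under neutral conditions, so C7 is not epimerised.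

Step 16
Reactants: 23 tert-butyl β-keto ester
Product: 24 β-keto ester with free E allylic C2 hydroxyl
Conditions: DDQ, CH2Cl2/pH 7 buffer, 0 °C
Reagents that add atoms: none
Why: Oxidative cleavage of the PMB ether with DDQ frees the allylic alcohol and leaves the silyl ethers and the β-keto ester in place.

Step 17
Reactants: 24 β-keto ester with free C2 hydroxyl
Product: 28 cyclohexanone (5S,6S,7S,10R) with C8 ketone and C10 methyl/vinyl, via acylketene 25 (not isolated), via ten-membered β-keto lactone 26 (not isolated), via β-keto acid 27 (not isolated)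
Conditions: o-xylene, 140 °C, slow addition to 0.5 mM, 2,6-di-tert-butyl-4-methylphenol (1 mol %)
Reagents that add atoms: none
Why: Proposed new method: thermolysis of the tert-butyl β-keto ester expels tert-butanol and gives acylketene 25, which the C2 allylic hydroxyl captures at high dilution to form the ten-membered (E)-allyl β-keto lactone 26; its hydrogen-bonded ester enol is a 3-oxa-(E,E)-cyclodeca-1,5-diene that should undergo a transannular Carroll [3,3] shift through a chair–chair transition state, forming C9–C10 and breaking O–C2, after which β-keto acid 27 loses CO2. The closest known reactions are the thermal Carroll rearrangement of allyl acetoacetates made in situ from tert-butyl acetoacetates or dioxinones and allylic alcohols, macrolactonisation by acylketene capture, the ester-enolate Claisen ring contraction of macrolactones and the Cope rearrangement of germacrenes to elemenes; new is the use of the Carroll shift as a transannular ring contraction. The temporary lactone is closed by O-acylation of the ketene, and the cyclohexanone is closed by the suprafacial [3,3] shift across that ring (ten-membered to six-membered contraction), the carbocycle forming as a chair trans-fused to the pericyclic chair. C10 is the only new stereocentre: the E alkene places C5 equatorial and the methyl axial on the pericyclic chair, and the substituents at C5 and C6 stay equatorial (only the C7 group is axial), which puts the vinyl group trans to the C5 side chain, whereas the flipped chair suffers a syn-axial methyl/OTBS clash. The step needs intramolecular rather than intermolecular ketene capture (0.5 mM, slow addition; capture is reversible while CO2 loss is not, so material funnels to 28) and no drift of the C11 methylene into conjugation with C8 (neutral, base-free medium).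

Step 18
Reactants: 28 cyclohexanone
Product: 29 C8 alcohol (8R, equatorial, cis to the C6 and C7 substituents)
Conditions: NaBH4, CeCl3·7H2O, MeOH/THF, −78 °C
Reagents that add atoms: none
Why: Luche reduction, in which the small cerium-activated borohydride should attack C8 axially, anti-periplanar to the axial C7 substituent, giving the equatorial alcohol without conjugate reduction of the acrylate.

Step 19
Reactants: 30 (tert-butyldimethylsilyloxy)acetaldehyde; 31 1,1,1,3,3,3-hexafluoropropan-2-yl acrylate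
Product: 32 hexafluoroisopropyl (3R)-4-[(tert-butyldimethylsilyl)oxy]-3-hydroxy-2-methylidenebutanoate
Conditions: α-isocupreine (10 mol %), DMF, −55 °C
Reagents that add atoms: none
Why: Cinchona-alkaloid-catalysed asymmetric Morita–Baylis–Hillman reaction of the activated acrylate, in which the quinine-derived catalyst is the pseudo-enantiomer of β-isocupreidine and should deliver the 3R carbinol from this α-silyloxy aldehyde.

Step 20
Reactants: 32 Morita–Baylis–Hillman adduct
Product: 33 3,4-bis-TBS ether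
Conditions: TBSOTf, 2,6-lutidine, CH2Cl2, −78 °C
Reagents that add atoms: tert-butyldimethylsilyl trifluoromethanesulfonate, CC(C)(C)[Si](C)(C)OS(=O)(=O)C(F)(F)F
Why: Silylation of the secondary allylic alcohol.

Step 21
Reactants: 33 bis-TBS hexafluoroisopropyl ester
Product: 34 (3R)-3,4-bis[(tert-butyldimethylsilyl)oxy]-2-methylidenebutanoic acid
Conditions: LiOH, THF/H2O, 0 °C; 1 M HCl to pH 3
Reagents that add atoms: lithium hydroxide, [Li+].[OH-]
Why: Mild saponification of the activated hexafluoroisopropyl ester gives the acid without β-elimination.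

Step 22
Reactants: 29 C8 alcohol; 34 side-chain acid
Product: 35 C8 ester (fully protected target)
Conditions: 2,4,6-Cl3C6H2COCl, Et3N, THF, rt; then 29, DMAP, toluene, rt
Reagents that add atoms: none
Why: Yamaguchi esterification, in which the mixed 2,4,6-trichlorobenzoic anhydride of 34 acylates the hindered C8 hydroxyl, the only free alcohol.

Step 23
Reactants: 35 C8 ester
Product: 36 C12 carboxylic acid
Conditions: Me3SiOTf, 2,6-lutidine, CH2Cl2, 0 °C; then pH 7 phosphate buffer
Reagents that add atoms: none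
Why: Silyl-triflate-mediated cleavage of a tert-butyl ester (O-silylation, loss of isobutene) under non-protic conditions, with the C6 oxygen still silylated so that the acid cannot lactonise.

Step 24
Reactants: 36 C12 carboxylic acid
Product: 37 CNP0348657.1 (target)
Conditions: HF·pyridine, pyridine, THF, 0 °C → rt; pH 7 buffer work-up
Reagents that add atoms: none
Why: Global fluoride desilylation removes the four TBS groups in a cold, buffered medium chosen to suppress lactonisation of C12 with the C6 hydroxyl and acyl migration.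

**Compound list**

1 | methyl (4R)-2,2-dimethyl-1,3-dioxolane-4-carboxylate | COC(=O)[C@H]1COC(C)(C)O1 | starting material
2 | (4R)-N-methoxy-N,2,2-trimethyl-1,3-dioxolane-4-carboxamide (Weinreb amide) | CON(C)C(=O)[C@H]1COC(C)(C)O1 | intermediate
3 | 1-[(4R)-2,2-dimethyl-1,3-dioxolan-4-yl]ethan-1-one | CC(=O)[C@H]1COC(C)(C)O1 | intermediate
4 | (2E)-3-[(4S)-2,2-dimethyl-1,3-dioxolan-4-yl]-N-methoxy-N-methylbut-2-enamide | CON(C)C(=O)/C=C(\C)[C@H]1COC(C)(C)O1 | intermediate
5 | (2E)-3-[(4S)-2,2-dimethyl-1,3-dioxolan-4-yl]but-2-enal | O=C/C=C(\C)[C@H]1COC(C)(C)O1 | intermediate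
6 | 4-tert-butoxy-4-oxobutanoic acid (mono-tert-butyl succinate) | CC(C)(C)OC(=O)CCC(=O)O | starting material
7 | (4R)-4-benzyl-1,3-oxazolidin-2-one | O=C1N[C@H](Cc2ccccc2)CO1 | starting material
8 | tert-butyl 4-[(4R)-4-benzyl-2-oxo-1,3-oxazolidin-3-yl]-4-oxobutanoate | CC(C)(C)OC(=O)CCC(=O)N1[C@H](Cc2ccccc2)COC1=O | intermediate
9 | C6 trimethylsilyl ether of 10 | O=C(N1[C@H](Cc2ccccc2)COC1=O)[C@@H](CC(=O)OC(C)(C)C)[C@@H](O[Si](C)(C)C)/C=C(\C)[C@H]1COC(C)(C)O1 | intermediate
10 | tert-butyl (3S,4S,5E)-3-{[(4R)-4-benzyl-2-oxo-1,3-oxazolidin-3-yl]carbonyl}-6-[(4S)-2,2-dimethyl-1,3-dioxolan-4-yl]-4-hydroxyhept-5-enoate (anti-aldol; C6 S, C7 S) | O=C(N1[C@H](Cc2ccccc2)COC1=O)[C@@H](CC(=O)OC(C)(C)C)[C@@H](O)/C=C(\C)[C@H]1COC(C)(C)O1 | intermediate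
11 | 4-O-TBS ether of 10 | O=C(N1[C@H](Cc2ccccc2)COC1=O)[C@@H](CC(=O)OC(C)(C)C)[C@@H](O[Si](C)(C)C(C)(C)C)/C=C(\C)[C@H]1COC(C)(C)O1 | intermediate
12 | Mannich base: 2-[(dimethylamino)methyl] derivative of 11 (C11 epimers) | O=C(N1[C@H](Cc2ccccc2)COC1=O)[C@@H](C(CN(C)C)C(=O)OC(C)(C)C)[C@@H](O[Si](C)(C)C(C)(C)C)/C=C(\C)[C@H]1COC(C)(C)O1 | intermediate
13 | methiodide of 12 | O=C(N1[C@H](Cc2ccccc2)COC1=O)[C@@H](C(C[N+](C)(C)C)C(=O)OC(C)(C)C)[C@@H](O[Si](C)(C)C(C)(C)C)/C=C(\C)[C@H]1COC(C)(C)O1.[I-] | intermediate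
14 | tert-butyl (3S,4S,5E)-3-{[(4R)-4-benzyl-2-oxo-1,3-oxazolidin-3-yl]carbonyl}-4-[(tert-butyldimethylsilyl)oxy]-6-[(4S)-2,2-dimethyl-1,3-dioxolan-4-yl]-2-methylidenehept-5-enoate | O=C(N1[C@H](Cc2ccccc2)COC1=O)[C@@H](C(=C)C(=O)OC(C)(C)C)[C@@H](O[Si](C)(C)C(C)(C)C)/C=C(\C)[C@H]1COC(C)(C)O1 | intermediate
15 | diol from 14: (3S,4S,5E,7S)-7,8-dihydroxy-6-methyl-2-methylideneoct-5-enoate with imide at C3 and OTBS at C4 | O=C(N1[C@H](Cc2ccccc2)COC1=O)[C@@H](C(=C)C(=O)OC(C)(C)C)[C@@H](O[Si](C)(C)C(C)(C)C)/C=C(\C)[C@H](O)CO | intermediate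
16 | 8-O-PMB ether of 15 (C1 hydroxyl free, 1S) | O=C(N1[C@H](Cc2ccccc2)COC1=O)[C@@H](C(=C)C(=O)OC(C)(C)C)[C@@H](O[Si](C)(C)C(C)(C)C)/C=C(\C)[C@H](O)COCc1ccc(OC)cc1 | intermediate
17 | C1 O-vinyl ether of 16 | O=C(N1[C@H](Cc2ccccc2)COC1=O)[C@@H](C(=C)C(=O)OC(C)(C)C)[C@@H](O[Si](C)(C)C(C)(C)C)/C=C(\C)[C@H](OC=C)COCc1ccc(OC)cc1 | intermediate
18 | tert-butyl (3S,4S,5R,6E)-3-{[(4R)-4-benzyl-2-oxo-1,3-oxazolidin-3-yl]carbonyl}-4-[(tert-butyldimethylsilyl)oxy]-8-[(4-methoxybenzyl)oxy]-6-methyl-2-methylidene-5-(2-oxoethyl)oct-6-enoate | O=C(N1[C@H](Cc2ccccc2)COC1=O)[C@@H](C(=C)C(=O)OC(C)(C)C)[C@@H](O[Si](C)(C)C(C)(C)C)[C@H](CC=O)/C(C)=C/COCc1ccc(OC)cc1 | intermediate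
19 | 5-(3-oxoprop-1-en-2-yl) analogue of 18 (5S) | O=C(N1[C@H](Cc2ccccc2)COC1=O)[C@@H](C(=C)C(=O)OC(C)(C)C)[C@@H](O[Si](C)(C)C(C)(C)C)[C@H](C(=C)C=O)/C(C)=C/COCc1ccc(OC)cc1 | intermediate
20 | 5-(3-hydroxyprop-1-en-2-yl) analogue of 18 (5S) | O=C(N1[C@H](Cc2ccccc2)COC1=O)[C@@H](C(=C)C(=O)OC(C)(C)C)[C@@H](O[Si](C)(C)C(C)(C)C)[C@H](C(=C)CO)/C(C)=C/COCc1ccc(OC)cc1 | intermediate
21 | C15 TBS ether of 20 | O=C(N1[C@H](Cc2ccccc2)COC1=O)[C@@H](C(=C)C(=O)OC(C)(C)C)[C@@H](O[Si](C)(C)C(C)(C)C)[C@H](C(=C)CO[Si](C)(C)C(C)(C)C)/C(C)=C/COCc1ccc(OC)cc1 | intermediate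
22 | (2S,3S,4S,5E)-2-(3-tert-butoxy-3-oxoprop-1-en-2-yl)-3-[(tert-butyldimethylsilyl)oxy]-4-{3-[(tert-butyldimethylsilyl)oxy]prop-1-en-2-yl}-7-[(4-methoxybenzyl)oxy]-5-methylhept-5-enoic acid | OC(=O)[C@@H](C(=C)C(=O)OC(C)(C)C)[C@@H](O[Si](C)(C)C(C)(C)C)[C@H](C(=C)CO[Si](C)(C)C(C)(C)C)/C(C)=C/COCc1ccc(OC)cc1 | intermediate
23 | tert-butyl (4S,5S,6S,7E)-4-(3-tert-butoxy-3-oxoprop-1-en-2-yl)-5-[(tert-butyldimethylsilyl)oxy]-6-{3-[(tert-butyldimethylsilyl)oxy]prop-1-en-2-yl}-9-[(4-methoxybenzyl)oxy]-7-methyl-3-oxonon-7-enoate | CC(C)(C)OC(=O)CC(=O)[C@@H](C(=C)C(=O)OC(C)(C)C)[C@@H](O[Si](C)(C)C(C)(C)C)[C@H](C(=C)CO[Si](C)(C)C(C)(C)C)/C(C)=C/COCc1ccc(OC)cc1 | intermediate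
24 | 9-hydroxy analogue of 23 (free C2 hydroxyl) | CC(C)(C)OC(=O)CC(=O)[C@@H](C(=C)C(=O)OC(C)(C)C)[C@@H](O[Si](C)(C)C(C)(C)C)[C@H](C(=C)CO[Si](C)(C)C(C)(C)C)/C(C)=C/CO | intermediate
25 | acylketene from 24 | O=C=CC(=O)[C@@H](C(=C)C(=O)OC(C)(C)C)[C@@H](O[Si](C)(C)C(C)(C)C)[C@H](C(=C)CO[Si](C)(C)C(C)(C)C)/C(C)=C/CO | intermediate
26 | (5S,6S,7S,8E)-5-(3-tert-butoxy-3-oxoprop-1-en-2-yl)-6-[(tert-butyldimethylsilyl)oxy]-7-{3-[(tert-butyldimethylsilyl)oxy]prop-1-en-2-yl}-8-methyl-1-oxacyclodec-8-ene-2,4-dione | O=C1CC(=O)[C@@H](C(=C)C(=O)OC(C)(C)C)[C@@H](O[Si](C)(C)C(C)(C)C)[C@H](C(=C)CO[Si](C)(C)C(C)(C)C)/C(C)=C/CO1 | intermediate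
27 | β-keto acid: C9 carboxylic acid of 28 (C9 epimers) | C=C[C@@]1(C)C(C(=O)O)C(=O)[C@@H](C(=C)C(=O)OC(C)(C)C)[C@@H](O[Si](C)(C)C(C)(C)C)[C@@H]1C(=C)CO[Si](C)(C)C(C)(C)C | intermediate
28 | tert-butyl 2-{(1S,2S,3S,4R)-2-[(tert-butyldimethylsilyl)oxy]-3-{3-[(tert-butyldimethylsilyl)oxy]prop-1-en-2-yl}-4-ethenyl-4-methyl-6-oxocyclohexyl}prop-2-enoate (5S,6S,7S,10R) | C=C[C@@]1(C)CC(=O)[C@@H](C(=C)C(=O)OC(C)(C)C)[C@@H](O[Si](C)(C)C(C)(C)C)[C@@H]1C(=C)CO[Si](C)(C)C(C)(C)C | intermediate
29 | tert-butyl 2-{(1R,2S,3S,4R,6R)-2-[(tert-butyldimethylsilyl)oxy]-3-{3-[(tert-butyldimethylsilyl)oxy]prop-1-en-2-yl}-4-ethenyl-6-hydroxy-4-methylcyclohexyl}prop-2-enoate (5S,6S,7R,8R,10R) | C=C[C@@]1(C)C[C@@H](O)[C@@H](C(=C)C(=O)OC(C)(C)C)[C@@H](O[Si](C)(C)C(C)(C)C)[C@@H]1C(=C)CO[Si](C)(C)C(C)(C)C | intermediate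
30 | (tert-butyldimethylsilyloxy)acetaldehyde | O=CCO[Si](C)(C)C(C)(C)C | starting material
31 | 1,1,1,3,3,3-hexafluoropropan-2-yl acrylate | C=CC(=O)OC(C(F)(F)F)C(F)(F)F | starting material
32 | 1,1,1,3,3,3-hexafluoropropan-2-yl (3R)-4-[(tert-butyldimethylsilyl)oxy]-3-hydroxy-2-methylidenebutanoate | C=C([C@@H](O)CO[Si](C)(C)C(C)(C)C)C(=O)OC(C(F)(F)F)C(F)(F)F | intermediate
33 | 1,1,1,3,3,3-hexafluoropropan-2-yl (3R)-3,4-bis[(tert-butyldimethylsilyl)oxy]-2-methylidenebutanoate | C=C([C@@H](O[Si](C)(C)C(C)(C)C)CO[Si](C)(C)C(C)(C)C)C(=O)OC(C(F)(F)F)C(F)(F)F | intermediate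
34 | (3R)-3,4-bis[(tert-butyldimethylsilyl)oxy]-2-methylidenebutanoic acid | C=C([C@@H](O[Si](C)(C)C(C)(C)C)CO[Si](C)(C)C(C)(C)C)C(=O)O | intermediate
35 | C8 ester of 29 with 34 (5S,6S,7R,8R,10R; 3'R): tert-butyl ester and four TBS ethers in place | C=C[C@@]1(C)C[C@@H](OC(=O)C(=C)[C@@H](O[Si](C)(C)C(C)(C)C)CO[Si](C)(C)C(C)(C)C)[C@@H](C(=C)C(=O)OC(C)(C)C)[C@@H](O[Si](C)(C)C(C)(C)C)[C@@H]1C(=C)CO[Si](C)(C)C(C)(C)C | intermediate
36 | C12 carboxylic acid of 35 (tetra-TBS ether of the target) | C=C[C@@]1(C)C[C@@H](OC(=O)C(=C)[C@@H](O[Si](C)(C)C(C)(C)C)CO[Si](C)(C)C(C)(C)C)[C@@H](C(=C)C(=O)O)[C@@H](O[Si](C)(C)C(C)(C)C)[C@@H]1C(=C)CO[Si](C)(C)C(C)(C)C | intermediate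
37 | CNP0348657.1 (5S,6S,7S,8R,10R; 3'R) | C=C[C@@]1(C)C[C@@H](OC(=O)C(=C)[C@@H](O)CO)[C@@H](C(=C)C(=O)O)[C@@H](O)[C@@H]1C(=C)CO | target

**Totals**

Total step count: 24.
Longest linear sequence: 20 steps (steps 1–3, 5–18, 22–24).

**Steps most likely to fail**

1. Step 17 (key step). Intermolecular capture of the acylketene may outrun closure of the ten-membered ring, or the transannular [3,3] shift may be too slow at temperatures at which the C11 methylene stays out of conjugation. Fallback with known chemistry, from 24 back to 28: methyl chloroformate and pyridine convert the allylic alcohol into the allylic methyl carbonate F1. Pd(PPh3)4 (zerovalent palladium) in THF ionises it, and the β-keto ester carbanion closes the six-membered ring at the substituted allyl terminus in an intramolecular Tsuji–Trost alkylation that forms the same C9–C10 bond and gives the cyclic tert-butyl β-keto ester F2 (C9 epimers). Heating this in wet toluene at 110 °C cleaves the β-keto tert-butyl ester with loss of CO2 and delivers ketone 28.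

2. Step 18. Facial selectivity of hydride delivery may be poor, because the axial C10 methyl shields the face that leads to the wanted equatorial alcohol. Fallback from 28 to 29: substrate control is replaced by catalyst control, a Corey–Bakshi–Shibata reduction with catecholborane and the matched enantiomer of 2-methyl-CBS-oxazaborolidine at −78 °C, which tells the branched C7 flank from the C9 methylene; no new compound is made.

3. Step 24. The liberated C6 hydroxyl may lactonise onto the C12 acid, or the C8 ester may shift to C6, during the acidic fluoride treatment. Fallback from 35 to 37: the order of unveiling is reversed. HF·pyridine acts first on 35 and gives the tetraol tert-butyl ester F3, whose hindered ester cannot lactonise; then Me3SiOTf/2,6-lutidine (excess, hydroxyls silylated transiently) cleaves the tert-butyl ester, and a pH 7 methanolic buffer work-up releases 37, isolated as its sodium salt.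

**Further compounds**

F1 | step 17 | allylic methyl carbonate of 24 | CC(C)(C)OC(=O)CC(=O)[C@@H](C(=C)C(=O)OC(C)(C)C)[C@@H](O[Si](C)(C)C(C)(C)C)[C@H](C(=C)CO[Si](C)(C)C(C)(C)C)/C(C)=C/COC(=O)OC
F2 | step 17 | cyclic tert-butyl β-keto ester (C9 tert-butoxycarbonyl derivative of 28, C9 epimers) | C=C[C@@]1(C)C(C(=O)OC(C)(C)C)C(=O)[C@@H](C(=C)C(=O)OC(C)(C)C)[C@@H](O[Si](C)(C)C(C)(C)C)[C@@H]1C(=C)CO[Si](C)(C)C(C)(C)C
F0 | step 18 | none | none
F3 | step 24 | tetraol tert-butyl ester (C12 tert-butyl ester of 37) | C=C[C@@]1(C)C[C@@H](OC(=O)C(=C)[C@@H](O)CO)[C@@H](C(=C)C(=O)OC(C)(C)C)[C@@H](O)[C@@H]1C(=C)CO
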